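Its constants are assumed; the result is computed.

The ratio I follow is what dissolution can hand over by the asked time against the Z charged, and I hold it side by side for two slurries.

Z 1.1 M; G 0.1 mol%; time 8.0 min

- E at 8.0 min, in percent of the Z charged
- concentration of Q in solution at 8.0 min, in percent of saturation

    Z ⇌ Q, rate k1*(cs1 - [Q]) while solid is left; crystals form when [Q] > cs1 (cs1 = 0.49 M, k1 = 0.00545 s⁻¹)
    J + G ⇌ X + G, rate k2*[G]*[J] forward; the back reaction follows from the equilibrium constant (K2 = 0.48, k2 = 14.5 M⁻¹ s⁻¹)
    E ⇌ J (K3 = 0.44, k3 = 0.00169 s⁻¹)
    Q ⇌ E (K4 = 8.93, k4 = 0.0132 s⁻¹)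

The flask's 1.1 M is more than the solubility 0.49 M, and so is the neighbour's 0.66 M, so each starts with solid under the solution.

Q passes to E with a half-life of 0.88 min, short against 8.0 min, so I treat Q as a quasi-steady-state intermediate: dissolution into Q equals passage out of it. Setting aside the return from E, [Q] stands at 29.2% of saturation and the feed is 0.113 M min⁻¹, alike in both flasks while solid lasts. Over 8.0 min this gives 82.5% for the flask, its feed share: steady feed times time, over the Z charged.

| Flask | Z charged | Feed share |
|---|---|---|
| flask | 1.1 M | 82.5% |
| neighbour | 0.66 M | 137% |

By this reckoning the flask ends with solid and the neighbour ends without it.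

In the flask, [Q] rises to its steady level with the rate constant k1 + k4, so E receives the feed after a lag of 0.894 min, and it drains into J with a forward half-life of 6.8 min. A constant feed against that first-order drain gives [E] = 0.574 M, which is 52.2% of the charge. The steady balance, now with the return from E, puts [Q] at 38.5% of saturation.

The forecast gives 53% and 38%, on the ground that “Solid Z should last the full 8 minutes”.

The simulation gives 51.3% and 37.4%, so the forecast held.

In the flask at 8.00 min, solid Z stands at 17.9% of the charge, so 82.1% has dissolved, with a feed share of 82.5%. The neighbour, charged with 0.66 M, has a feed share of 137%, and the same feed of 0.113 M min⁻¹ takes its charge through in 5.82 min, earlier than 8.0 min. In the neighbour at 8.00 min, solid Z stands at 0%, Q at 10.4% and E at 67.9% of its charge.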